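The cyclohexane is cut across two opposite bonds, C1–C6 and C3–C4. Methyl vinyl ketone supplies C6–C5–C4 and the C4 methyl. A glycolate-dianion equivalent, a 5H-oxazol-4-one carrying a 2-phosphonioethyl arm, supplies C1–C2–C3 and the side-chain carbon on C1. A one-flask catalytic asymmetric Michael addition followed by intramolecular Wittig olefination joins both bonds, fixes the quaternary C1 and leaves a C3=C4 alkene. The key step thus exploits the 1,4-relationship of the oxygenated C1 and the methyl-bearing C4 in the six-membered ring. The C1 hydroxyl later steers an epoxide that is converted to the trans bromochloride, and the ester becomes the dienyl side chain.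

Key step: step 4

Remark: ring atoms are numbered as in the target name (C1 carbinol, C3 = CHCl, C4 = C(CH3)Br); each chiral catalyst named in step 12 and its fallback is the antipode expected to give the drawn configuration and would be exchanged for its mirror image if the sense of induction proved opposite.

Step 1
Reactants: 1 benzamide; 2 chloroacetyl chloride
Product: 3 N-(2-chloroacetyl)benzamide
Conditions: toluene, 110 °C
Reagents that add atoms: none
Why: Thermal N-acylation of the primary amide by the acid chloride (imide formation) should proceed with loss of HCl and brings in the chloromethyl carbon that becomes C1 of the target.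

Step 2
Reactants: 3 N-(2-chloroacetyl)benzamide
Product: 4 2-phenyl-1,3-oxazol-4(5H)-one
Conditions: NaH (1.0 equiv), THF, 0 °C to rt
Reagents that add atoms: none
Why: Deprotonation of the imide and 5-exo-tet O-alkylation by the chloromethyl group (intramolecular Williamson-type cyclisation, the usual entry to 5H-oxazol-4-ones) should close the oxazolone, whose ring CH2 is now strongly acidic.

Step 3
Reactants: 4 2-phenyl-1,3-oxazol-4(5H)-one; 5 vinyltriphenylphosphonium bromide
Product: 6 [2-(4-oxo-2-phenyl-4,5-dihydro-1,3-oxazol-5-yl)ethyl]triphenylphosphonium tetrafluoroborate (racemic)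
Conditions: Et3N (10 mol %), 4 (1.3 equiv), CH2Cl2, 0 °C to rt; then aq. NaBF4 wash
Reagents that add atoms: sodium tetrafluoroborate [Na+].F[B-](F)(F)F
Why: Conjugate (Michael) addition of the aromatic 4-oxidooxazole to the vinylphosphonium salt should give the mono-alkylated oxazolone, because the ylide formed is protonated at once by the far more acidic oxazolone C–H so that no olefination intervenes; the new stereocentre is racemic and is erased in step 4, and the tetrafluoroborate exchange removes the halide that would bind to the hydrogen-bond catalyst.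

Step 4
Reactants: 6 [2-(4-oxo-2-phenyl-4,5-dihydro-1,3-oxazol-5-yl)ethyl]triphenylphosphonium tetrafluoroborate; 7 methyl vinyl ketone (but-3-en-2-one)
Product: 9 (5R)-8-methyl-2-phenyl-1-oxa-3-azaspiro[4.5]deca-2,7-dien-4-one, via Michael adduct 8 (not isolated)
Conditions: quinidine- or quinine-derived tertiary amine–squaramide catalyst (10 mol %, the pseudoenantiomer that furnishes (5R)-8), 7 (1.1 equiv), CH2Cl2, −40 °C; volatiles removed; then KN(SiMe3)2 (1.05 equiv), THF, −78 to 0 °C, same flask
Reagents that add atoms: none
Why: The catalyst amine deprotonates the oxazolone C–H of 6 (by far the most acidic site) and the aromatic 4-oxidooxazole, held by the squaramide, adds through C5 to the β-carbon of 7, which makes the C1–C6 ring bond and gives ketone 8; KN(SiMe3)2 then removes the next most acidic proton, α to phosphorus, and the non-stabilised ylide attacks the methyl ketone of the same molecule to give an oxaphosphetane that collapses to the C3=C4 alkene (the C3–C4 ring bond) and Ph3P=O. The closest known reaction type is the tandem Michael addition–intramolecular Wittig [3+3] cyclohexene annulation, its first half being an organocatalytic conjugate addition of a 5H-oxazol-4-one to an enone. The six-membered carbocycle closes by 6-exo-trig attack of the ylide carbon on the ketone, and the ring enforces the cis alkene. The only new stereocentre, the spiro carbon that becomes C1, is set in the Michael step by the catalyst, which must deliver 7 to the si face of the enolate carbon; once quaternary it cannot epimerise. The step needs C- rather than O-alkylation and olefination of the ketone rather than of the oxazolone carbonyl: the soft enolate–soft acceptor pairing secures the first, ylide attack on the ring carbonyl would need a four-membered ring, and the acidity order (oxazolone C–H, then P–CH2, then ketone α-CH) keeps the two bond formations in sequence.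

Step 5
Reactants: 9 (5R)-8-methyl-2-phenyl-1-oxa-3-azaspiro[4.5]deca-2,7-dien-4-one
Product: 10 (1R)-1-hydroxy-4-methylcyclohex-3-ene-1-carboxylic acid
Conditions: NaOH (4 M aq.), EtOH, 80 °C; then HCl to pH 2
Reagents that add atoms: sodium hydroxide [Na+].[OH-]; water O
Why: Basic hydrolysis of the cyclic N-acyl imidate (both carbon–nitrogen acyl bonds are cleaved) should release the tertiary α-hydroxy acid, whose quaternary stereocentre cannot epimerise.

Step 6
Reactants: 10 (1R)-1-hydroxy-4-methylcyclohex-3-ene-1-carboxylic acid
Product: 11 methyl (1R)-1-hydroxy-4-methylcyclohex-3-ene-1-carboxylate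
Conditions: MeI, K2CO3, DMF, rt
Reagents that add atoms: iodomethane CI
Why: SN2 alkylation of the carboxylate by iodomethane (esterification) should be chemoselective, since the hindered tertiary hydroxyl is not deprotonated by carbonate.

Step 7
Reactants: 11 methyl (1R)-1-hydroxy-4-methylcyclohex-3-ene-1-carboxylate
Product: 12 methyl (1R,3R,6S)-3-hydroxy-6-methyl-7-oxabicyclo[4.1.0]heptane-3-carboxylate (epoxide oxygen cis to the hydroxyl)
Conditions: VO(acac)2 (5 mol %), t-BuOOH (1.5 equiv), CH2Cl2, rt
Reagents that add atoms: tert-butyl hydroperoxide CC(C)(C)OO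
Why: Hydroxyl-directed vanadium-catalysed epoxidation, in which the vanadium alkoxide of the homoallylic tertiary C1–OH delivers the peroxide oxygen intramolecularly (as with terpinen-4-ol), should place the epoxide oxygen on the ring face of the hydroxyl and so set C3 and C4 relative to C1.

Step 8
Reactants: 12 methyl (1R,3R,6S)-3-hydroxy-6-methyl-7-oxabicyclo[4.1.0]heptane-3-carboxylate
Product: 13 methyl (1R,3S,4S)-3-chloro-1,4-dihydroxy-4-methylcyclohexane-1-carboxylate
Conditions: Li2CuCl4 (1.5 equiv), THF, 0 °C to rt; aq. NH4Cl
Reagents that add atoms: dilithium tetrachlorocuprate [Li+].[Li+].Cl[Cu-2](Cl)(Cl)Cl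
Why: SN2 opening of the trisubstituted epoxide by chloride at the less hindered secondary carbon C3 (trans-diaxial, Fürst–Plattner course) should invert C3 and place chlorine anti to the C1 hydroxyl, while the tertiary C4–O bond keeps the configuration of the epoxide oxygen.

Step 9
Reactants: 13 methyl (1R,3S,4S)-3-chloro-1,4-dihydroxy-4-methylcyclohexane-1-carboxylate
Product: 14 methyl (1R,3S,4S)-4-bromo-3-chloro-1-hydroxy-4-methylcyclohexane-1-carboxylate
Conditions: HBr (33% in AcOH, 5 equiv), CH2Cl2, 0 °C to rt
Reagents that add atoms: hydrogen bromide Br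
Why: SN1 substitution with neighbouring-group participation should replace the tertiary C4 hydroxyl with net retention, because the antiperiplanar C3 chlorine bridges the developing cation and bromide opens the chloronium ion at the tertiary carbon anti to chlorine (Br trans to Cl, cis to the C1 hydroxyl), whereas the C1 hydroxyl, α to the ester, does not ionise.

Step 10
Reactants: 14 methyl (1R,3S,4S)-4-bromo-3-chloro-1-hydroxy-4-methylcyclohexane-1-carboxylate
Product: 16 (1R,3S,4S)-4-bromo-3-chloro-4-methyl-1-[3-(trimethylsilyl)prop-1-en-2-yl]cyclohexan-1-ol, via bis(silylmethyl) carbinol 15 (not isolated)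
Conditions: Me3SiCH2MgCl (5 equiv), CeCl3 (5 equiv), THF, −78 °C to rt; then SiO2, CH2Cl2
Reagents that add atoms: (trimethylsilyl)methylmagnesium chloride C[Si](C)(C)C[Mg]Cl
Why: Double addition of the weakly basic organocerium reagent to the ester followed by Peterson elimination of one β-silyl alcohol unit on silica gel (allylsilane synthesis from esters) should give the 2-substituted allylsilane without elimination of the tertiary bromide or secondary chloride and without touching a stereocentre.

Step 11
Reactants: 16 (1R,3S,4S)-4-bromo-3-chloro-4-methyl-1-[3-(trimethylsilyl)prop-1-en-2-yl]cyclohexan-1-ol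
Product: 17 trimethyl({(1R,3S,4S)-4-bromo-3-chloro-4-methyl-1-[3-(trimethylsilyl)prop-1-en-2-yl]cyclohexyl}oxy)silane
Conditions: N-(trimethylsilyl)imidazole (2 equiv), CH2Cl2, rt
Reagents that add atoms: N-(trimethylsilyl)imidazole C[Si](C)(C)n1ccnc1
Why: Silylation of the tertiary hydroxyl (silyl ether protection) should mask the only protic group, which would otherwise consume the boron catalyst of the next step.

Step 12
Reactants: 17 trimethyl({(1R,3S,4S)-4-bromo-3-chloro-4-methyl-1-[3-(trimethylsilyl)prop-1-en-2-yl]cyclohexyl}oxy)silane; 18 3-methylbut-2-enal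
Product: 20 (1R,3S,4S)-4-bromo-3-chloro-1-[(4S)-4-hydroxy-6-methylhepta-1,5-dien-2-yl]-4-methylcyclohexan-1-ol, via bis(trimethylsilyl) ether 19 (not isolated)
Conditions: acyloxyborane catalyst (20 mol %) made in the flask from (2S,3S)-2-O-(2,6-diisopropoxybenzoyl)tartaric acid and BH3·THF, EtCN, −78 °C; then aq. citric acid, THF, 0 °C
Reagents that add atoms: none
Why: In this catalytic enantioselective Hosomi–Sakurai allylation the 2-substituted allylsilane should attack the boron-bound enal in 1,2-fashion through its CH2 terminus with allyl transposition, the tartrate-derived acyloxyborane directing it to the si face of the aldehyde to set the 4S carbinol (the remote ring stereocentres exert no influence), and mild acid then cleaves both trimethylsilyl ethers.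

Compound list
1 | benzamide | NC(=O)c1ccccc1 | starting material
2 | chloroacetyl chloride | ClCC(Cl)=O | starting material
3 | N-(2-chloroacetyl)benzamide | O=C(CCl)NC(=O)c1ccccc1 | intermediate
4 | 2-phenyl-1,3-oxazol-4(5H)-one | O=C1COC(c2ccccc2)=N1 | intermediate
5 | vinyltriphenylphosphonium bromide | C=C[P+](c1ccccc1)(c2ccccc2)c3ccccc3.[Br-] | starting material
6 | [2-(4-oxo-2-phenyl-4,5-dihydro-1,3-oxazol-5-yl)ethyl]triphenylphosphonium tetrafluoroborate (racemic) | O=C1N=C(c2ccccc2)OC1CC[P+](c3ccccc3)(c4ccccc4)c5ccccc5.F[B-](F)(F)F | intermediate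
7 | methyl vinyl ketone (but-3-en-2-one) | CC(=O)C=C | starting material
8 | {2-[(5R)-4-oxo-5-(3-oxobutyl)-2-phenyl-4,5-dihydro-1,3-oxazol-5-yl]ethyl}triphenylphosphonium tetrafluoroborate (not isolated) | O=C1N=C(c2ccccc2)O[C@@]1(CC[P+](c3ccccc3)(c4ccccc4)c5ccccc5)CCC(C)=O.F[B-](F)(F)F | intermediate
9 | (5R)-8-methyl-2-phenyl-1-oxa-3-azaspiro[4.5]deca-2,7-dien-4-one | O=C1N=C(c2ccccc2)O[C@@]13CCC(C)=CC3 | intermediate
10 | (1R)-1-hydroxy-4-methylcyclohex-3-ene-1-carboxylic acid | O=C(O)[C@@]1(O)CCC(C)=CC1 | intermediate
11 | methyl (1R)-1-hydroxy-4-methylcyclohex-3-ene-1-carboxylate | COC(=O)[C@@]1(O)CCC(C)=CC1 | intermediate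
12 | methyl (1R,3R,6S)-3-hydroxy-6-methyl-7-oxabicyclo[4.1.0]heptane-3-carboxylate | COC(=O)[C@@]1(O)CC[C@]2(C)O[C@@H]2C1 | intermediate
13 | methyl (1R,3S,4S)-3-chloro-1,4-dihydroxy-4-methylcyclohexane-1-carboxylate | COC(=O)[C@@]1(O)CC[C@](C)(O)[C@@H](Cl)C1 | intermediate
14 | methyl (1R,3S,4S)-4-bromo-3-chloro-1-hydroxy-4-methylcyclohexane-1-carboxylate | COC(=O)[C@@]1(O)CC[C@](C)(Br)[C@@H](Cl)C1 | intermediate
15 | (1R,3S,4S)-4-bromo-3-chloro-1-[2-hydroxy-1,3-bis(trimethylsilyl)propan-2-yl]-4-methylcyclohexan-1-ol (not isolated) | C[Si](C)(C)CC(O)(C[Si](C)(C)C)[C@@]1(O)CC[C@](C)(Br)[C@@H](Cl)C1 | intermediate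
16 | (1R,3S,4S)-4-bromo-3-chloro-4-methyl-1-[3-(trimethylsilyl)prop-1-en-2-yl]cyclohexan-1-ol | C=C(C[Si](C)(C)C)[C@@]1(O)CC[C@](C)(Br)[C@@H](Cl)C1 | intermediate
17 | trimethyl({(1R,3S,4S)-4-bromo-3-chloro-4-methyl-1-[3-(trimethylsilyl)prop-1-en-2-yl]cyclohexyl}oxy)silane | C=C(C[Si](C)(C)C)[C@@]1(O[Si](C)(C)C)CC[C@](C)(Br)[C@@H](Cl)C1 | intermediate
18 | 3-methylbut-2-enal | CC(C)=CC=O | starting material
19 | bis(trimethylsilyl) ether of 20 (not isolated) | C=C(C[C@H](O[Si](C)(C)C)C=C(C)C)[C@@]1(O[Si](C)(C)C)CC[C@](C)(Br)[C@@H](Cl)C1 | intermediate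
20 | (1R,3S,4S)-4-bromo-3-chloro-1-[(4S)-4-hydroxy-6-methylhepta-1,5-dien-2-yl]-4-methylcyclohexan-1-ol | C=C(C[C@H](O)C=C(C)C)[C@@]1(O)CC[C@](C)(Br)[C@@H](Cl)C1 | target

Total step count: 12. Longest linear sequence: 12 steps (from 1 and 2 to 20).

Steps most likely to fail

Step 4. The conjugate addition may show poor enantiofacial control, because the enolate carries its own phosphonium counter-ion. In the olefination stage, retro-Michael cleavage of 8 or ketone enolisation may outrun ylide formation. The fallback makes the two ring bonds separately and sets out from oxazolone 4. C-alkylation with 4-bromo-2-methylbut-1-ene (K2CO3, NaI, DMF) should give 5-(3-methylbut-3-en-1-yl)-2-phenyl-1,3-oxazol-4(5H)-one F1. Palladium-catalysed asymmetric allylic alkylation of F1 with allyl acetate (Pd2(dba)3·CHCl3 as the zerovalent palladium source, the appropriate enantiomer of the DACH-phenyl Trost ligand, Et3N, CH2Cl2) should set the quaternary centre and give (5R)-5-(3-methylbut-3-en-1-yl)-2-phenyl-5-(prop-2-en-1-yl)-1,3-oxazol-4(5H)-one F2. Ring-closing metathesis with the second-generation Grubbs catalyst RuCl2(=CHPh)(PCy3)(H2IMes) then comes back to the route at 9.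

Step 9. The β-chloro tertiary cation may react as an open ion, with loss of facial control at C4. It may also be captured by the cis C1 hydroxyl to form an oxygen bridge, or lose a proton. The fallback places bromine first by an anti addition and sets out from acid 10. Bromolactonisation (N-bromosuccinimide, NaHCO3, CH2Cl2/H2O) should give (1R,4S,5S)-4-bromo-1-hydroxy-4-methyl-6-oxabicyclo[3.2.1]octan-7-one F3, with bromine anti to the lactone oxygen and cis to the C1 hydroxyl. K2CO3 in MeOH opens the lactone, and the liberated alkoxide displaces bromide to give methyl (1S,3R,6R)-3-hydroxy-6-methyl-7-oxabicyclo[4.1.0]heptane-3-carboxylate F4, the epoxide with oxygen trans to the hydroxyl. HBr in Et2O reopens F4 at the tertiary carbon with inversion to give methyl (1R,3S,4S)-4-bromo-1,3-dihydroxy-4-methylcyclohexane-1-carboxylate F5. Retentive chlorination of the secondary alcohol through its chlorosulfite (SOCl2, catalytic TiCl4, CH2Cl2) comes back to the route at 14.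

Step 12. The catalyst may turn over slowly or control the aldehyde face poorly with the hindered β,β-disubstituted enal. The fallback separates bond formation from stereocontrol and sets out from 17. Allylation of 18 promoted by BF3·OEt2 (CH2Cl2, −78 °C; aq. citric acid work-up) should give (1R,3S,4S)-4-bromo-3-chloro-1-(4-hydroxy-6-methylhepta-1,5-dien-2-yl)-4-methylcyclohexan-1-ol F6 as both carbinol epimers. Dess–Martin periodinane (NaHCO3, CH2Cl2) oxidises only the secondary allylic alcohol to 2-[(1R,3S,4S)-4-bromo-3-chloro-1-hydroxy-4-methylcyclohexyl]-6-methylhepta-1,5-dien-4-one F7. Corey–Bakshi–Shibata reduction with the (R)-2-methyl-oxazaborolidine and BH3·SMe2 (THF, −30 °C) comes back to the route at 20.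

Further compounds
F1 | step 4 | 5-(3-methylbut-3-en-1-yl)-2-phenyl-1,3-oxazol-4(5H)-one (racemic) | C=C(C)CCC1OC(c2ccccc2)=NC1=O
F2 | step 4 | (5R)-5-(3-methylbut-3-en-1-yl)-2-phenyl-5-(prop-2-en-1-yl)-1,3-oxazol-4(5H)-one | O=C1N=C(c2ccccc2)O[C@@]1(CC=C)CCC(C)=C
F3 | step 9 | (1R,4S,5S)-4-bromo-1-hydroxy-4-methyl-6-oxabicyclo[3.2.1]octan-7-one | O=C1O[C@H]2C[C@]1(O)CC[C@]2(C)Br
F4 | step 9 | methyl (1S,3R,6R)-3-hydroxy-6-methyl-7-oxabicyclo[4.1.0]heptane-3-carboxylate | COC(=O)[C@@]1(O)CC[C@@]2(C)O[C@H]2C1
F5 | step 9 | methyl (1R,3S,4S)-4-bromo-1,3-dihydroxy-4-methylcyclohexane-1-carboxylate | COC(=O)[C@@]1(O)CC[C@](C)(Br)[C@@H](O)C1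
F6 | step 12 | (1R,3S,4S)-4-bromo-3-chloro-1-(4-hydroxy-6-methylhepta-1,5-dien-2-yl)-4-methylcyclohexan-1-ol (both side-chain carbinol epimers) | C=C(CC(O)C=C(C)C)[C@@]1(O)CC[C@](C)(Br)[C@@H](Cl)C1
F7 | step 12 | 2-[(1R,3S,4S)-4-bromo-3-chloro-1-hydroxy-4-methylcyclohexyl]-6-methylhepta-1,5-dien-4-one | C=C(CC(=O)C=C(C)C)[C@@]1(O)CC[C@](C)(Br)[C@@H](Cl)C1
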